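**Retrosynthetic overview**
- Target ⇒ macrocyclic aldehyde ester: the C9 carboxyl is reduced to CH2OH last, and the dienyl side chain comes from olefination of a CH2CHO arm at C1.
- Eleven-membered carbocycle ⇒ intramolecular Horner–Wadsworth–Emmons closure of C9=C10 onto one of two identical CH2CHO arms of a symmetric C1 unit; this ring closure breaks the symmetry and sets C1 by relay from C4.
- C4–C6 triad ⇒ Sharpless kinetic-resolution epoxidation of a bis-allylic alcohol, then Mitsunobu inversion at C4 with senecioic acid; C3–C4 ⇒ Nozaki–Hiyama–Kishi union of an E-vinyl iodide with an enal phosphonate.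
- Symmetric C1 unit ⇒ dearomatising reductive methylation of methyl isonicotinate and ring opening: pyridine C4 becomes C1, the four ring CH carbons become two CH2CH(OMe)2 arms, nitrogen is excised.
- Ring order: oxirane first (step 7), carbocycle second (step 10).

Assumption: compounds 1, 2, 7, 8, 14 and 18 are bought; the locants C1–C11 in the text are those of the eleven-membered ring (C1 quaternary, C4 acyloxy carbon, C5/C6 oxirane carbons, C9 the CH2OH-bearing olefin carbon), in which the target is 1R,4S,5S,6R.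

**Route**

Step 1
Reactants: 1 methyl isonicotinate (methyl pyridine-4-carboxylate); 2 iodomethane
Product: 4 methyl 4,4-dimethoxy-2-(2,2-dimethoxyethyl)-2-methylbutanoate, via dihydropyridine ester 3 (not isolated)
Conditions: K (2.2 equiv), NH3(l)/THF, t-BuOH (1 equiv), −78 °C; 2 (1.5 equiv); evaporate NH3; then HCl (3 equiv, 1.25 M in MeOH), 0 °C → rt
Reagents that add atoms: methanol (CO)
Why: Proposed new method: dissolving-metal reduction of the ester-activated pyridine should give a dianion that is protonated on nitrogen by t-BuOH and C-methylated at the C4 ester enolate, as in the Birch reductive alkylation of benzoates (closest known reaction type, with the Birch reduction of pyridines to 1,4-dihydropyridines and their hydrolysis to glutaraldehydes), after which acidic methanol turns both enamine arms of 3 into dimethyl acetals and expels nitrogen as NH4Cl; no stereocentre is formed.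

Step 2
Reactants: 4 methyl 4,4-dimethoxy-2-(2,2-dimethoxyethyl)-2-methylbutanoate
Product: 5 4,4-dimethoxy-2-(2,2-dimethoxyethyl)-2-methylbutanal
Conditions: i-Bu2AlH (1.1 equiv), CH2Cl2, −78 °C; aq. KNaC4H4O6
Reagents that add atoms: none
Why: Partial ester reduction, in which the aluminium hemiacetal of an alpha-quaternary ester survives at −78 °C and collapses to the non-enolisable aldehyde on work-up; no stereocentre.

Step 3
Reactants: 5 4,4-dimethoxy-2-(2,2-dimethoxyethyl)-2-methylbutanal
Product: 6 (E)-1-iodo-5,5-dimethoxy-3-(2,2-dimethoxyethyl)-3-methylpent-1-ene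
Conditions: CrCl2 (6 equiv), CHI3 (2 equiv), THF/dioxane, 0 °C → rt
Reagents that add atoms: iodoform (IC(I)I)
Why: Takai olefination, in which the gem-dichromium reagent adds to the hindered aldehyde and eliminates to the E-vinyl iodide (normally >15:1), fixing the E geometry of the later C2=C3 bond while the acetals stay intact.

Step 4
Reactants: 7 allyl 2-(diethoxyphosphoryl)acetate; 8 5-bromo-2-methylpent-2-ene
Product: 9 allyl 2-(diethoxyphosphoryl)-6-methylhept-5-enoate (racemic)
Conditions: NaH (1.05 equiv), NaI (cat.), DMF, 0 → 60 °C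
Reagents that add atoms: none
Why: SN2 alkylation of the sodium phosphonoacetate by the primary bromide gives the alpha-substituted Horner–Wadsworth–Emmons reagent; its stereocentre is racemic and disappears in step 10.

Step 5
Reactants: 9 allyl 2-(diethoxyphosphoryl)-6-methylhept-5-enoate
Product: 11 allyl (E)-2-(diethoxyphosphoryl)-6-methyl-7-oxohept-5-enoate, via allylic alcohol 10 (not isolated)
Conditions: SeO2 (1.5 equiv), dioxane/H2O (20:1), 80 °C
Reagents that add atoms: selenium dioxide (O=[Se]=O)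
Why: Riley allylic oxidation (ene reaction then [2,3]-shift) attacks the E-methyl group of the trisubstituted olefin and carries the alcohol 10 on to the E-enal, which fixes the E geometry of the future C5=C6 unit.

Step 6
Reactants: 6 (E)-1-iodo-5,5-dimethoxy-3-(2,2-dimethoxyethyl)-3-methylpent-1-ene; 11 allyl (E)-2-(diethoxyphosphoryl)-6-methyl-7-oxohept-5-enoate
Product: 12 allyl (5E,8E)-2-(diethoxyphosphoryl)-7-hydroxy-12,12-dimethoxy-10-(2,2-dimethoxyethyl)-6,10-dimethyldodeca-5,8-dienoate (racemic carbinol; both phosphonate epimers)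
Conditions: CrCl2 (4 equiv), NiCl2 (2 mol %), DMSO/THF, rt
Reagents that add atoms: none
Why: Nozaki–Hiyama–Kishi coupling, in which the alkenylchromium species formed from 6 with retention of E geometry adds 1,2 to the enal in the presence of ester, phosphonate and acetals; the C4 carbinol is racemic and is resolved in step 7.

Step 7
Reactants: 12 allyl (5E,8E)-2-(diethoxyphosphoryl)-7-hydroxy-12,12-dimethoxy-10-(2,2-dimethoxyethyl)-6,10-dimethyldodeca-5,8-dienoate
Product: 13 allyl 2-(diethoxyphosphoryl)-4-[(2R,3R)-3-[(1R,2E)-1-hydroxy-6,6-dimethoxy-4-(2,2-dimethoxyethyl)-4-methylhex-2-en-1-yl]-3-methyloxiran-2-yl]butanoate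
Conditions: Ti(OiPr)4 (10 mol %), D-(−)-diisopropyl tartrate (14 mol %), t-BuOOH (0.5 equiv), 4 Å molecular sieves, CH2Cl2, −20 °C
Reagents that add atoms: tert-butyl hydroperoxide (CC(C)(C)OO)
Why: Sharpless kinetic resolution, in which the D-(−)-tartrate catalyst epoxidises the trisubstituted olefin of the 4R enantiomer about a hundred times faster and from the face that gives the erythro epoxy alcohol, so the reagent fixes C5 and C6 as in the target and C4 as its epimer, leaving the 4S alcohol behind at about half conversion.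

Step 8
Reactants: 13 epoxy alcohol from step 7; 14 3-methylbut-2-enoic acid
Product: 15 allyl 2-(diethoxyphosphoryl)-4-[(2R,3S)-3-[(1S,2E)-6,6-dimethoxy-4-(2,2-dimethoxyethyl)-4-methyl-1-(3-methylbut-2-enoyloxy)hex-2-en-1-yl]-3-methyloxiran-2-yl]butanoate
Conditions: PPh3 (2 equiv), diisopropyl azodicarboxylate (2 equiv), toluene, 0 °C → rt
Reagents that add atoms: none
Why: Mitsunobu esterification, in which the senecioate displaces the alkoxyphosphonium of the allylic C4 alcohol by SN2 with inversion to the 4S configuration of the target (SN2' attack is blocked by the neopentyl C2) and the ester is installed in the same operation.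

Step 9
Reactants: 15 senecioate bis-acetal from step 8
Product: 16 allyl 2-(diethoxyphosphoryl)-4-[(2R,3S)-3-[(1S,2E)-4-methyl-1-(3-methylbut-2-enoyloxy)-6-oxo-4-(2-oxoethyl)hex-2-en-1-yl]-3-methyloxiran-2-yl]butanoate
Conditions: pyridinium p-toluenesulfonate (20 mol %), acetone/H2O (9:1), 45 °C
Reagents that add atoms: water (O)
Why: Mild acid-catalysed acetal hydrolysis should unmask both aliphatic dimethyl acetals faster than the trisubstituted oxirane opens, giving two identical CH2CHO arms on C1; no stereocentre changes.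

Step 10
Reactants: 16 dialdehyde phosphonate from step 9
Product: 17 allyl (1S,2S,3E,5S,7E,11R)-1,5-dimethyl-2-(3-methylbut-2-enoyloxy)-5-(2-oxoethyl)-12-oxabicyclo[9.1.0]dodeca-3,7-diene-8-carboxylate
Conditions: LiCl (10 equiv), DBU (3 equiv), MeCN, 1 mM (syringe-pump addition, 12 h), rt → 40 °C
Reagents that add atoms: none
Why: Proposed new method: in this Masamune–Roush Horner–Wadsworth–Emmons macrocyclisation the C9 phosphonate anion must choose one of the two diastereotopic CH2CHO arms, and the transition state that keeps H at C4 and CH3 at C1 eclipsed with the rigid E-C2=C3 olefin, with the larger OCOR and CH2CHO groups on the outer face, has the C1/C4 relationship of the target, so C4 should relay to C1 across the olefin (selectivity unproven, C1 epimer removed by chromatography), while the stabilised phosphonate and the ring both place the ester trans to C11; closest known reaction types are Horner–Wadsworth–Emmons macrocyclisations of cembranoids and diastereotopic-group-selective ring closures.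

Step 11
Reactants: 17 macrocyclic aldehyde from step 10; 18 diethyl (2-methylprop-2-en-1-yl)phosphonate
Product: 19 allyl (1S,2S,3E,5R,7E,11R)-1,5-dimethyl-2-(3-methylbut-2-enoyloxy)-5-[(2E)-4-methylpenta-2,4-dien-1-yl]-12-oxabicyclo[9.1.0]dodeca-3,7-diene-8-carboxylate
Conditions: 18 (1.3 equiv), LiN(SiMe3)2 (1.25 equiv), THF/DMPU, −78 °C; add 17; −78 °C → rt
Reagents that add atoms: none
Why: Horner–Wadsworth–Emmons olefination with the lithiated allylic phosphonate (alpha-attack, then elimination) gives the E-1,3-diene, the aldehyde reacting far faster than either ester at −78 °C; no stereocentre changes.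

Step 12
Reactants: 19 macrocyclic allyl ester from step 11
Product: 20 (1S,2S,3E,5R,7E,11R)-1,5-dimethyl-2-(3-methylbut-2-enoyloxy)-5-[(2E)-4-methylpenta-2,4-dien-1-yl]-12-oxabicyclo[9.1.0]dodeca-3,7-diene-8-carboxylic acid
Conditions: Pd(PPh3)4 (5 mol %), morpholine (5 equiv), THF, rt
Reagents that add atoms: none
Why: Tsuji–Trost deallylation, in which the palladium catalyst ionises the unhindered allyl ester and morpholine traps the allyl unit, while the hindered secondary allylic senecioate, the oxirane and the diene are left alone.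

Step 13
Reactants: 20 macrocyclic acid from step 12
Product: 22 [(1S,2S,3E,5R,7E,11R)-8-(hydroxymethyl)-1,5-dimethyl-5-[(2E)-4-methylpenta-2,4-dien-1-yl]-12-oxabicyclo[9.1.0]dodeca-3,7-dien-2-yl] 3-methylbut-2-enoate, via mixed carbonic anhydride 21 (not isolated)
Conditions: i-BuOCOCl (1.1 equiv), N-methylmorpholine (1.1 equiv), THF, −15 °C; then NaBH4 (3 equiv), H2O, 0 °C
Reagents that add atoms: isobutyl chloroformate (CC(C)COC(Cl)=O; its atoms stay in 21 and are lost again before 22)
Why: Activation of the conjugated acid as the mixed anhydride and NaBH4 reduction gives the primary allylic alcohol by 1,2-hydride delivery under conditions that leave the senecioate and the oxirane untouched, which completes the target.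

**Compound list**

1 | methyl isonicotinate | COC(=O)c1ccncc1 | starting material
2 | iodomethane | CI | starting material
3 | methyl 4-methyl-1,4-dihydropyridine-4-carboxylate | COC(=O)C1(C)C=CNC=C1 | intermediate
4 | methyl 4,4-dimethoxy-2-(2,2-dimethoxyethyl)-2-methylbutanoate | COC(OC)CC(C)(CC(OC)OC)C(=O)OC | intermediate
5 | 4,4-dimethoxy-2-(2,2-dimethoxyethyl)-2-methylbutanal | COC(OC)CC(C)(CC(OC)OC)C=O | intermediate
6 | (E)-1-iodo-5,5-dimethoxy-3-(2,2-dimethoxyethyl)-3-methylpent-1-ene | COC(OC)CC(C)(CC(OC)OC)/C=C/I | intermediate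
7 | allyl 2-(diethoxyphosphoryl)acetate | C=CCOC(=O)CP(=O)(OCC)OCC | starting material
8 | 5-bromo-2-methylpent-2-ene | CC(C)=CCCBr | starting material
9 | allyl 2-(diethoxyphosphoryl)-6-methylhept-5-enoate (racemic) | CC(C)=CCCC(C(=O)OCC=C)P(=O)(OCC)OCC | intermediate
10 | allyl (E)-2-(diethoxyphosphoryl)-7-hydroxy-6-methylhept-5-enoate (racemic) | OC/C(C)=C/CCC(C(=O)OCC=C)P(=O)(OCC)OCC | intermediate
11 | allyl (E)-2-(diethoxyphosphoryl)-6-methyl-7-oxohept-5-enoate (racemic) | O=C/C(C)=C/CCC(C(=O)OCC=C)P(=O)(OCC)OCC | intermediate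
12 | allyl (5E,8E)-2-(diethoxyphosphoryl)-7-hydroxy-12,12-dimethoxy-10-(2,2-dimethoxyethyl)-6,10-dimethyldodeca-5,8-dienoate (racemic carbinol; both phosphonate epimers) | COC(OC)CC(C)(CC(OC)OC)/C=C/C(O)/C(C)=C/CCC(C(=O)OCC=C)P(=O)(OCC)OCC | intermediate
13 | allyl 2-(diethoxyphosphoryl)-4-[(2R,3R)-3-[(1R,2E)-1-hydroxy-6,6-dimethoxy-4-(2,2-dimethoxyethyl)-4-methylhex-2-en-1-yl]-3-methyloxiran-2-yl]butanoate (both phosphonate epimers) | COC(OC)CC(C)(CC(OC)OC)/C=C/[C@@H](O)[C@@]1(C)O[C@@H]1CCC(C(=O)OCC=C)P(=O)(OCC)OCC | intermediate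
14 | 3-methylbut-2-enoic acid (senecioic acid) | CC(C)=CC(=O)O | starting material
15 | allyl 2-(diethoxyphosphoryl)-4-[(2R,3S)-3-[(1S,2E)-6,6-dimethoxy-4-(2,2-dimethoxyethyl)-4-methyl-1-(3-methylbut-2-enoyloxy)hex-2-en-1-yl]-3-methyloxiran-2-yl]butanoate | COC(OC)CC(C)(CC(OC)OC)/C=C/[C@H](OC(=O)C=C(C)C)[C@@]1(C)O[C@@H]1CCC(C(=O)OCC=C)P(=O)(OCC)OCC | intermediate
16 | allyl 2-(diethoxyphosphoryl)-4-[(2R,3S)-3-[(1S,2E)-4-methyl-1-(3-methylbut-2-enoyloxy)-6-oxo-4-(2-oxoethyl)hex-2-en-1-yl]-3-methyloxiran-2-yl]butanoate | O=CCC(C)(CC=O)/C=C/[C@H](OC(=O)C=C(C)C)[C@@]1(C)O[C@@H]1CCC(C(=O)OCC=C)P(=O)(OCC)OCC | intermediate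
17 | allyl (1S,2S,3E,5S,7E,11R)-1,5-dimethyl-2-(3-methylbut-2-enoyloxy)-5-(2-oxoethyl)-12-oxabicyclo[9.1.0]dodeca-3,7-diene-8-carboxylate | O=CC[C@@]1(C)/C=C/[C@H](OC(=O)C=C(C)C)[C@@]2(C)O[C@@H]2CC/C(C(=O)OCC=C)=C\C1 | intermediate
18 | diethyl (2-methylprop-2-en-1-yl)phosphonate | C=C(C)CP(=O)(OCC)OCC | starting material
19 | allyl (1S,2S,3E,5R,7E,11R)-1,5-dimethyl-2-(3-methylbut-2-enoyloxy)-5-[(2E)-4-methylpenta-2,4-dien-1-yl]-12-oxabicyclo[9.1.0]dodeca-3,7-diene-8-carboxylate | C=C(C)/C=C/C[C@@]1(C)/C=C/[C@H](OC(=O)C=C(C)C)[C@@]2(C)O[C@@H]2CC/C(C(=O)OCC=C)=C\C1 | intermediate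
20 | (1S,2S,3E,5R,7E,11R)-1,5-dimethyl-2-(3-methylbut-2-enoyloxy)-5-[(2E)-4-methylpenta-2,4-dien-1-yl]-12-oxabicyclo[9.1.0]dodeca-3,7-diene-8-carboxylic acid | C=C(C)/C=C/C[C@@]1(C)/C=C/[C@H](OC(=O)C=C(C)C)[C@@]2(C)O[C@@H]2CC/C(C(=O)O)=C\C1 | intermediate
21 | isobutyl carbonic anhydride of acid 20 | C=C(C)/C=C/C[C@@]1(C)/C=C/[C@H](OC(=O)C=C(C)C)[C@@]2(C)O[C@@H]2CC/C(C(=O)OC(=O)OCC(C)C)=C\C1 | intermediate
22 | [(1S,2S,3E,5R,7E,11R)-8-(hydroxymethyl)-1,5-dimethyl-5-[(2E)-4-methylpenta-2,4-dien-1-yl]-12-oxabicyclo[9.1.0]dodeca-3,7-dien-2-yl] 3-methylbut-2-enoate | C=C(C)/C=C/C[C@@]1(C)/C=C/[C@H](OC(=O)C=C(C)C)[C@@]2(C)O[C@@H]2CC/C(CO)=C\C1 | target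

**Totals**
Total step count: 13. Longest linear sequence: 11 steps (steps 1, 2, 3, 6, 7, 8, 9, 10, 11, 12, 13); steps 4 and 5 form the side branch.

**Steps most likely to fail, with fallbacks**

Step 10 (ring closure and control of C1). The eleven-membered ring may close slowly, and the preference for the target C1 epimer may be small. The fallback sets out from 16 and comes back at 19. Dialdehyde 16 is treated with one equivalent of Ph3P=CHC(O)CH3 (CH2Cl2, rt), which olefinates one arm statistically. The two C1-epimeric mono-enones are separated by preparative HPLC, and the epimer with the target array is allyl 2-(diethoxyphosphoryl)-4-[(2R,3S)-3-[(1S,2E,4R,6E)-4-methyl-1-(3-methylbut-2-enoyloxy)-8-oxo-4-(2-oxoethyl)nona-2,6-dien-1-yl]-3-methyloxiran-2-yl]butanoate F5. With only one aldehyde left, the LiCl/DBU ring closure (MeCN, 1 mM) no longer decides any stereocentre and gives the macrocyclic enone, allyl (1S,2S,3E,5R,7E,11R)-1,5-dimethyl-2-(3-methylbut-2-enoyloxy)-5-[(2E)-4-oxopent-2-en-1-yl]-12-oxabicyclo[9.1.0]dodeca-3,7-diene-8-carboxylate F6. Methylenation of the ketone with Ph3P=CH2 (from Ph3PCH3Br and KOt-Bu, THF, 0 °C) then gives 19.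

Step 1 (reductive methylation of the pyridine ester). The reduced pyridine may dimerise, over-reduce or be attacked at the ester. The fallback sets out from iodomethane 2 and comes back at 4, and replaces the dearomatisation by oxidative cleavage of a carbocycle. Purchased methyl cyclopent-3-ene-1-carboxylate is deprotonated with LiN(i-Pr)2 (THF, −78 °C) and methylated with 2 to give methyl 1-methylcyclopent-3-ene-1-carboxylate F1. Ozonolysis (O3, CH2Cl2/MeOH, −78 °C; Me2S) gives methyl 2-methyl-4-oxo-2-(2-oxoethyl)butanoate F2, which is acetalised without isolation (TsOH, HC(OMe)3, MeOH) to 4.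

Step 8 (Mitsunobu inversion at a hindered carbinol with a weakly acidic partner). The fallback sets out from 13 and comes back at 15, and inverts C4 by oxidation and reduction instead of substitution. Dess–Martin periodinane oxidises 13 to the epoxy enone, allyl 2-(diethoxyphosphoryl)-4-[(2R,3S)-3-[(2E)-6,6-dimethoxy-4-(2,2-dimethoxyethyl)-4-methylhex-2-enoyl]-3-methyloxiran-2-yl]butanoate F3. LiBH(s-Bu)3 (THF, −78 °C) should deliver hydride anti to the oxirane C–O bond (Felkin–Anh) and in the 1,2 sense, because the beta carbon is neopentyl, giving the threo alcohol, allyl 2-(diethoxyphosphoryl)-4-[(2R,3R)-3-[(1S,2E)-1-hydroxy-6,6-dimethoxy-4-(2,2-dimethoxyethyl)-4-methylhex-2-en-1-yl]-3-methyloxiran-2-yl]butanoate F4. Esterification with 14 (2,4,6-trichlorobenzoyl chloride, Et3N, DMAP, toluene) with retention then gives 15.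

**Further compounds**

F1 | step 1 | methyl 1-methylcyclopent-3-ene-1-carboxylate | COC(=O)C1(C)CC=CC1
F2 | step 1 | methyl 2-methyl-4-oxo-2-(2-oxoethyl)butanoate | COC(=O)C(C)(CC=O)CC=O
F3 | step 8 | allyl 2-(diethoxyphosphoryl)-4-[(2R,3S)-3-[(2E)-6,6-dimethoxy-4-(2,2-dimethoxyethyl)-4-methylhex-2-enoyl]-3-methyloxiran-2-yl]butanoate | COC(OC)CC(C)(CC(OC)OC)/C=C/C(=O)[C@@]1(C)O[C@@H]1CCC(C(=O)OCC=C)P(=O)(OCC)OCC
F4 | step 8 | allyl 2-(diethoxyphosphoryl)-4-[(2R,3R)-3-[(1S,2E)-1-hydroxy-6,6-dimethoxy-4-(2,2-dimethoxyethyl)-4-methylhex-2-en-1-yl]-3-methyloxiran-2-yl]butanoate | COC(OC)CC(C)(CC(OC)OC)/C=C/[C@H](O)[C@@]1(C)O[C@@H]1CCC(C(=O)OCC=C)P(=O)(OCC)OCC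
F5 | step 10 | allyl 2-(diethoxyphosphoryl)-4-[(2R,3S)-3-[(1S,2E,4R,6E)-4-methyl-1-(3-methylbut-2-enoyloxy)-8-oxo-4-(2-oxoethyl)nona-2,6-dien-1-yl]-3-methyloxiran-2-yl]butanoate | CC(=O)/C=C/C[C@](C)(CC=O)/C=C/[C@H](OC(=O)C=C(C)C)[C@@]1(C)O[C@@H]1CCC(C(=O)OCC=C)P(=O)(OCC)OCC
F6 | step 10 | allyl (1S,2S,3E,5R,7E,11R)-1,5-dimethyl-2-(3-methylbut-2-enoyloxy)-5-[(2E)-4-oxopent-2-en-1-yl]-12-oxabicyclo[9.1.0]dodeca-3,7-diene-8-carboxylate | CC(=O)/C=C/C[C@@]1(C)/C=C/[C@H](OC(=O)C=C(C)C)[C@@]2(C)O[C@@H]2CC/C(C(=O)OCC=C)=C\C1
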